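Everything rests on cutting both C–CH3 bonds of the side-chain carbinol. The CH2CH2C(CH3)2OH chain on C6 of ring A and the free hydroxyl on neighbouring C5 are treated as an opened dihydrocoumarin: the carbinol carbon was a lactone carbonyl bound to O5. In one operation excess MeMgBr adds twice to this aryl ester, forms both C–CH3 bonds, opens the temporary ring and releases O5–H. The precursor is the finished isoflavone, ring B dimethylchromene included, with the six-membered lactone spanning C6 and O5 and with O7 and O2' as triisopropylsilyl ethers. Built on symmetric phloroglucinol, the same lactone earlier steers the closure of ring C to the oxygen lying para to the chain.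

Key step: step 10

Assumption: Kanzonol T has no stereocentre, so no stereocontrol is needed. Chroman-2-one numbering is used for 3 and 11. Isoflavone numbering with primed ring B positions is used from 12 on.

Design remark: the pyran ring of ring B is annulated on 4. There the chelated ortho-acyl phenol fixes both the carbon (between the two oxygens) and the oxygen (para to the acyl group) that take part. A 2',4'-dihydroxyphenyl ring without such an acyl group would be expected to react mainly at C5'. The double bond is kept saturated through the Lewis-acid steps and restored in step 9.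

Step 1
Reactants: 1 phloroglucinol; 2 acrylic acid
Product: 3 5,7-dihydroxychroman-2-one (5,7-dihydroxy-3,4-dihydrocoumarin)
Conditions: Amberlyst-15, toluene, reflux, Dean–Stark (1 in 1.5-fold excess)
Reagents that add atoms: none
Why: Acid-catalysed Friedel–Crafts conjugate addition (hydroarylation) of acrylic acid followed by lactonisation is a known route from polyphenols to 3,4-dihydrocoumarins, and the threefold symmetry of 1 makes all ring carbons equivalent, so the chain position is unambiguous.

Step 2
Reactants: 4 2,4-dihydroxyacetophenone; 5 3-methylbut-2-enal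
Product: 6 1-(5-hydroxy-2,2-dimethyl-2H-chromen-6-yl)ethan-1-one
Conditions: ethylenediammonium diacetate (10 mol%), toluene, reflux
Reagents that add atoms: none
Why: Aldol-type condensation, dehydration to the ortho-quinone methide and oxa-6π electrocyclisation is the standard chromene annulation of resorcinols, and in 4 the hydrogen bond of 2-OH to the acetyl group reserves that oxygen and directs C–C bond formation to C3, so the angular 5-hydroxy-6-acyl chromene is the known product.

Step 3
Reactants: 6 1-(5-hydroxy-2,2-dimethyl-2H-chromen-6-yl)ethan-1-one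
Product: 7 1-(5-hydroxy-2,2-dimethylchroman-6-yl)ethan-1-one
Conditions: H2 (1 atm), 10% Pd/C, EtOAc, rt
Reagents that add atoms: none
Why: Catalytic hydrogenation saturates the styrene-type C3=C4 bond well before the chelated aryl ketone reacts, and it parks the acid-labile chromene as a chroman that tolerates the Lewis acids of steps 6 and 7.

Step 4
Reactants: 7 1-(5-hydroxy-2,2-dimethylchroman-6-yl)ethan-1-one
Product: 8 1-(5-methoxy-2,2-dimethylchroman-6-yl)ethan-1-one
Conditions: MeI, K2CO3, DMF, 50 °C
Reagents that add atoms: iodomethane (CI)
Why: Williamson O-methylation of the only phenol gives an ether that is inert to hot BF3·OEt2 and keeps this oxygen from condensing with the ketone of 11 to a 2-arylbenzofuran.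

Step 5
Reactants: 8 1-(5-methoxy-2,2-dimethylchroman-6-yl)ethan-1-one
Product: 10 (5-methoxy-2,2-dimethylchroman-6-yl)acetic acid, via thiomorpholide 9 (not isolated)
Conditions: S8, morpholine, 130 °C; then NaOH, EtOH–H2O, reflux; HCl
Reagents that add atoms: sulfur (S1SSSSSSS1) and morpholine (C1COCCN1), which end up only in 9; water (O), which supplies both oxygen atoms of the carboxyl group of 10
Why: The Willgerodt–Kindler reaction moves the oxidised carbon of an aryl methyl ketone to the chain terminus as a thioamide, and alkaline hydrolysis of the crude thiomorpholide is the classical way to the arylacetic acid, with aryl ethers untouched.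

Step 6
Reactants: 3 5,7-dihydroxychroman-2-one; 10 (5-methoxy-2,2-dimethylchroman-6-yl)acetic acid
Product: 12 5-hydroxy-9-(5-methoxy-2,2-dimethylchroman-6-yl)-3,4-dihydro-2H,10H-pyrano[2,3-f]chromene-2,10-dione (isoflavone with 7-OH, 2'-OMe and the C6–CH2CH2C(=O)–O5 lactone), via deoxybenzoin 11 (not isolated)
Conditions: BF3·OEt2 (neat), 80 °C; then DMF, MsCl, 55 to 70 °C; ice-water
Reagents that add atoms: N,N-dimethylformamide (CN(C)C=O), source of C2–H
Why: BF3-mediated Friedel–Crafts acylation of a resorcinol, followed in the same flask by formylation of the active methylene with the DMF/MsCl iminium salt and cyclisation, is the established one-pot deoxybenzoin route to isoflavones; C8 of 3 is ortho to 7-OH and para to 5-OH, the site at which resorcinols and 5,7-dihydroxycoumarins are acylated, and in 11 the ketone has the lactone oxygen on one side, so only 7-OH can close ring C and the chain ends up on C6.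

Step 7
Reactants: 12 the 7-hydroxy-2'-methoxy lactone-bridged isoflavone
Product: 13 5-hydroxy-9-(5-hydroxy-2,2-dimethylchroman-6-yl)-3,4-dihydro-2H,10H-pyrano[2,3-f]chromene-2,10-dione (7,2'-dihydroxy lactone-bridged isoflavone)
Conditions: BBr3 (4 equiv), CH2Cl2, −78 to 0 °C; ice-water
Reagents that add atoms: none
Why: Boron tribromide ether cleavage removes the twisted and therefore basic 2'-methyl ether at low temperature, conditions under which 2,2-dimethylchromans and aryl ester lactones are known to survive.

Step 8
Reactants: 13 the 7,2'-dihydroxy lactone-bridged isoflavone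
Product: 14 7,2'-bis-O-triisopropylsilyl ether of 13 (ring B still a chroman)
Conditions: TIPSOTf (2.5 equiv), 2,6-lutidine, CH2Cl2, 0 °C to rt
Reagents that add atoms: triisopropylsilyl trifluoromethanesulfonate (CC(C)[Si](OS(=O)(=O)C(F)(F)F)(C(C)C)C(C)C)
Why: Silylation with the triflate and a hindered non-nucleophilic base reaches the doubly ortho-substituted 2'-OH as well as the acidic 7-OH without touching the lactone, and the two ethers block phenol oxidation in step 9, remove every acidic proton for step 10 and fall together in step 11.

Step 9
Reactants: 14 the bis-silylated chroman lactone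
Product: 15 5-(triisopropylsilyloxy)-9-[2,2-dimethyl-5-(triisopropylsilyloxy)-2H-chromen-6-yl]-3,4-dihydro-2H,10H-pyrano[2,3-f]chromene-2,10-dione (key-step precursor: isoflavone-fused dihydrocoumarin with the ring B chromene)
Conditions: DDQ (1.2 equiv), 1,4-dioxane, 90 °C
Reagents that add atoms: none
Why: DDQ dehydrogenation of 2,2-dimethylchromans to 2,2-dimethylchromenes runs by hydride abstraction from the benzylic C4 position, which here has two ortho oxygen donors on the electron-rich ring B, whereas the benzylic CH2 of the lactone sits on the acyl-substituted ring A and dihydrocoumarins need much more forcing conditions.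

Step 10
Reactants: 15 the bis-silylated chromene lactone
Product: 17 7,2'-bis-O-triisopropylsilyl Kanzonol T, via methyl ketone 16 (not isolated)
Conditions: MeMgBr (4 equiv), THF, −78 to −20 °C; aq NH4Cl
Reagents that add atoms: methylmagnesium bromide (C[Mg]Br), two methyl groups
Why: MeMgBr attacks the lactone carbonyl, the tetrahedral magnesium alkoxide collapses with loss of the C5 aryloxide (ring opening) to give methyl ketone 16, and a second equivalent adds to 16 to give the tertiary alkoxide, so both C–CH3 bonds are made in one flask. The closest known reaction type is the double Grignard addition to 3,4-dihydrocoumarins, which gives 2-(3-hydroxy-3-methylbutyl)phenols. No ring is closed and no stereocentre is created; one ring is opened. The step needs chemoselectivity for the ester over C4=O and C2 of ring C: an aryl ester of an acidic, acyl-substituted phenol is far more electrophilic than the vinylogous ester of the chromone, and uncatalysed addition of MeMgBr to isoflavones is slow at −78 °C. After the first addition the O5 magnesium phenoxide chelates O4 and feeds electron density into the chromone, which closes that pathway for the rest of the reaction. With O7 and O2' silylated there is no acidic proton and no ring B phenoxide that could add to C2, so a modest excess of reagent suffices.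

Step 11
Reactants: 17 7,2'-bis-O-triisopropylsilyl Kanzonol T
Product: 18 Kanzonol T
Conditions: TBAF (2.5 equiv), AcOH (2.5 equiv), THF, 0 °C
Reagents that add atoms: none
Why: Fluoride cleaves both aryl silyl ethers under acetic acid buffering, which keeps the medium near neutral so that ring C is not opened by base and the tertiary alcohol is neither dehydrated nor cyclised onto a flanking phenol by acid.

Compound list
1 | phloroglucinol | Oc1cc(O)cc(O)c1 | starting material
2 | acrylic acid | C=CC(=O)O | starting material
3 | 5,7-dihydroxychroman-2-one | O=C1CCc2c(O)cc(O)cc2O1 | intermediate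
4 | 2,4-dihydroxyacetophenone | CC(=O)c1ccc(O)cc1O | starting material
5 | 3-methylbut-2-enal | CC(C)=CC=O | starting material
6 | 1-(5-hydroxy-2,2-dimethyl-2H-chromen-6-yl)ethan-1-one | CC(=O)c1ccc2OC(C)(C)C=Cc2c1O | intermediate
7 | 1-(5-hydroxy-2,2-dimethylchroman-6-yl)ethan-1-one | CC(=O)c1ccc2OC(C)(C)CCc2c1O | intermediate
8 | 1-(5-methoxy-2,2-dimethylchroman-6-yl)ethan-1-one | CC(=O)c1ccc2OC(C)(C)CCc2c1OC | intermediate
9 | 2-(5-methoxy-2,2-dimethylchroman-6-yl)-1-(morpholin-4-yl)ethane-1-thione (not isolated) | S=C(Cc1ccc2OC(C)(C)CCc2c1OC)N1CCOCC1 | intermediate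
10 | (5-methoxy-2,2-dimethylchroman-6-yl)acetic acid | OC(=O)Cc1ccc2OC(C)(C)CCc2c1OC | intermediate
11 | 8-[(5-methoxy-2,2-dimethylchroman-6-yl)acetyl]-5,7-dihydroxychroman-2-one (not isolated) | O=C1CCc2c(O)cc(O)c(C(=O)Cc3ccc4OC(C)(C)CCc4c3OC)c2O1 | intermediate
12 | 7-hydroxy-2'-methoxy lactone-bridged isoflavone, ring B chroman | O=C1CCc2c(O)cc3occ(-c4ccc5OC(C)(C)CCc5c4OC)c(=O)c3c2O1 | intermediate
13 | 7,2'-dihydroxy lactone-bridged isoflavone, ring B chroman | O=C1CCc2c(O)cc3occ(-c4ccc5OC(C)(C)CCc5c4O)c(=O)c3c2O1 | intermediate
14 | 7,2'-bis-O-TIPS lactone-bridged isoflavone, ring B chroman | O=C1CCc2c(O[Si](C(C)C)(C(C)C)C(C)C)cc3occ(-c4ccc5OC(C)(C)CCc5c4O[Si](C(C)C)(C(C)C)C(C)C)c(=O)c3c2O1 | intermediate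
15 | 7,2'-bis-O-TIPS lactone-bridged isoflavone, ring B chromene (key-step precursor) | O=C1CCc2c(O[Si](C(C)C)(C(C)C)C(C)C)cc3occ(-c4ccc5OC(C)(C)C=Cc5c4O[Si](C(C)C)(C(C)C)C(C)C)c(=O)c3c2O1 | intermediate
16 | 5-hydroxy-6-(3-oxobutyl)-7,2'-bis-O-TIPS isoflavone with ring B chromene (not isolated) | CC(=O)CCc1c(O[Si](C(C)C)(C(C)C)C(C)C)cc2occ(-c3ccc4OC(C)(C)C=Cc4c3O[Si](C(C)C)(C(C)C)C(C)C)c(=O)c2c1O | intermediate
17 | 7,2'-bis-O-triisopropylsilyl Kanzonol T (key-step product) | CC(C)(O)CCc1c(O[Si](C(C)C)(C(C)C)C(C)C)cc2occ(-c3ccc4OC(C)(C)C=Cc4c3O[Si](C(C)C)(C(C)C)C(C)C)c(=O)c2c1O | intermediate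
18 | Kanzonol T | CC(C)(O)CCc1c(O)cc2occ(-c3ccc4c(c3O)C=CC(C)(C)O4)c(=O)c2c1O | target

Total step count: 11. Longest linear sequence: 10 (steps 2 to 5, then 6 to 11, from 4 to 18).

Steps most likely to fail

Step 10. MeMgBr may attack ring C, by conjugate addition at C2 or by addition to C4=O, before the ester is consumed. Alternatively, enolisation of ketone 16 may stall the sequence after the first methyl transfer. The fallback sets out from 15 and comes back at 17. The lactone is first opened with methanol (MeOH, catalytic DMAP, rt) to the 5-hydroxy methyl propanoate, methyl ester F1. The first equivalent of MeMgBr then only deprotonates the chelated 5-OH. The chromone is therefore already deactivated as its magnesium chelate before any carbon nucleophile meets an electrophile. Ordinary double addition to the alkyl ester follows (MeMgBr premixed with anhydrous CeCl3, THF, −78 to 0 °C, which also suppresses enolisation) and gives 17.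

Step 6. Site selectivity of the acylation may erode through attack at C6 of 3, between the two hydroxyls. The lactone then ends up on the wrong oxygen of the isoflavone. The fallback sets out from 12 as obtained and comes back at 14. It lets the silyl group, not the acylation site, decide where the lactone sits.
- The starting material is 12 mixed with the isomer that carries the lactone on O7 and a free 5-OH, O7-lactone isomer F2.
- BBr3 as in step 7 converts the mixture into 13 and the demethylated O7-lactone F3.
- LiOH, THF–H2O, 0 °C, then careful acidification, opens both lactones to the same 6-(2-carboxyethyl)-5,7,2'-trihydroxy compound, hydroxy acid F4.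
- TIPSOTf/2,6-lutidine followed by AcOH–THF–H2O, which hydrolyses only the silyl ester, gives the 7,2'-bis-silylated acid F5. Its chelated 5-OH is the only free phenol.
- EDC·HCl with catalytic DMAP in CH2Cl2 then closes the lactone necessarily on O5 to give 14.

Only material whose ring C closed toward the oxygen next to the chain is lost.

Step 9. Hydride abstraction next to the bulky 2'-silyl ether may be sluggish, so that dehydrogenation of the lactone ring begins to compete at the temperature required. The fallback sets out from 14 and comes back at 15. Hydride abstraction is replaced by hydrogen-atom abstraction and elimination. NBS with catalytic AIBN in PhCF3 at 80 °C brominates the more electron-rich benzylic position to give the racemic ring B 4-bromochroman F6. Warming F6 with 2,4,6-collidine in toluene removes HBr to give 15.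

Further compounds
F1 | step 10 | methyl 3-{5-hydroxy-4-oxo-7-(triisopropylsilyloxy)-3-[2,2-dimethyl-5-(triisopropylsilyloxy)-2H-chromen-6-yl]-4H-chromen-6-yl}propanoate | COC(=O)CCc1c(O[Si](C(C)C)(C(C)C)C(C)C)cc2occ(-c3ccc4OC(C)(C)C=Cc4c3O[Si](C(C)C)(C(C)C)C(C)C)c(=O)c2c1O
F2 | step 6 | 5-hydroxy-7-(5-methoxy-2,2-dimethylchroman-6-yl)-3,4-dihydro-2H,6H-pyrano[3,2-g]chromene-2,6-dione (lactone on O7, free 5-OH) | O=C1CCc2c(O1)cc3occ(-c4ccc5OC(C)(C)CCc5c4OC)c(=O)c3c2O
F3 | step 6 | 5-hydroxy-7-(5-hydroxy-2,2-dimethylchroman-6-yl)-3,4-dihydro-2H,6H-pyrano[3,2-g]chromene-2,6-dione | O=C1CCc2c(O1)cc3occ(-c4ccc5OC(C)(C)CCc5c4O)c(=O)c3c2O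
F4 | step 6 | 3-[5,7-dihydroxy-3-(5-hydroxy-2,2-dimethylchroman-6-yl)-4-oxo-4H-chromen-6-yl]propanoic acid | OC(=O)CCc1c(O)cc2occ(-c3ccc4OC(C)(C)CCc4c3O)c(=O)c2c1O
F5 | step 6 | 7,2'-bis-O-triisopropylsilyl ether of F4 | OC(=O)CCc1c(O[Si](C(C)C)(C(C)C)C(C)C)cc2occ(-c3ccc4OC(C)(C)CCc4c3O[Si](C(C)C)(C(C)C)C(C)C)c(=O)c2c1O
F6 | step 9 | 14 with bromine at the benzylic C4 of the ring B chroman (racemic) | O=C1CCc2c(O[Si](C(C)C)(C(C)C)C(C)C)cc3occ(-c4ccc5OC(C)(C)CC(Br)c5c4O[Si](C(C)C)(C(C)C)C(C)C)c(=O)c3c2O1
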